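**Retrosynthetic overview**
- Feature: in labdane numbering the target is a trans-decalin (rings A and B) with 4β-Me (C19, axial), 4α-CO2Me (C18, equatorial), 6α-OH and 8α-OH. The equatorial O6 on ring B and the equatorial C18 on C4 of ring A are peri neighbours across C5, so the core is a 4,4-dimethyl labdane oxidised only at the methyl group that faces O6.
- Side chain: C14–OOH by SN2 inversion of a 14R allylic sulfonate; C13–C14 by Nozaki–Hiyama–Kishi coupling of the C13 enol triflate with an (S)-butenolide acetaldehyde made from (S)-3-hydroxydihydrofuran-2(3H)-one.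
- Core: the C18 ester comes from methanolysis of the 18,6α-lactone, the lactone from RuO4 oxidation of the 6α,18-ether, and the ether from the 6α-alkoxyl radical by 1,5-hydrogen transfer (C18–O6 bond, new C4 stereocentre). The radical precursor comes from larixol by side-chain cleavage, ketalisation, hydration of C8=C17 and 8-O-silylation.
- Ring order: rings A and B come from larixol; the tetrahydrofuran ring O6–C6–C5–C4–C18 is closed in the key step and later opened as the lactone; the butenolide ring is closed on the side fragment before the coupling.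

Key step: step 7

Assumption: labdane numbering is used (C18 = 4α substituent, C19 = 4β methyl, C20 = C10 methyl), the SMILES is read as 14S with an (S) butenolide γ-carbon, and larixol and (S)-3-hydroxydihydrofuran-2(3H)-one are taken as purchasable.

**Route**

Step 1
Reactants: 1 larixol
Product: 2 larixyl acetate (6α-acetoxylabda-8(17),14-dien-13-ol)
Conditions: Ac2O, pyridine, rt
Reagents that add atoms: acetic anhydride, CC(=O)OC(C)=O
Why: Acylation with acetic anhydride in pyridine should esterify only the secondary equatorial 6α-OH, because the tertiary allylic 13-OH is inert to uncatalysed acetylation at room temperature.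

Step 2
Reactants: 2 larixyl acetate
Product: 3 6α-acetoxy-14,15-dinorlabd-8(17)-en-13-one
Conditions: KMnO4, MgSO4, acetone/H2O, 0 °C to rt
Reagents that add atoms: none
Why: Permanganate degradation of a tertiary vinyl carbinol (dihydroxylation of the monosubstituted C14=C15 alkene, then glycol cleavage between C13 and C14) should leave the C13 methyl ketone, the hindered 1,1-disubstituted C8=C17 alkene reacting more slowly under buffered cold conditions.

Step 3
Reactants: 3 6α-acetoxy-14,15-dinorlabd-8(17)-en-13-one; 4 ethylene glycol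
Product: 5 6α-acetoxy-13,13-ethylenedioxy-14,15-dinorlabd-8(17)-ene
Conditions: pyridinium p-toluenesulfonate (cat.), benzene, reflux, Dean–Stark
Reagents that add atoms: ethylene glycol (4), OCCO
Why: Acid-catalysed ketalisation with azeotropic removal of water masks C13 so that the later 8-OH cannot close onto it, and the weakly acidic pyridinium salt should leave the exocyclic alkene in place.

Step 4
Reactants: 5 6α-acetoxy-13,13-ethylenedioxy-14,15-dinorlabd-8(17)-ene
Product: 7 6α-acetoxy-13,13-ethylenedioxy-14,15-dinorlabdan-8α-ol, via 8α-hydroperoxide 6 (not isolated)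
Conditions: Co(acac)2 (cat.), PhSiH3, O2 (1 atm), THF, rt
Reagents that add atoms: dioxygen, O=O
Why: Mukaiyama hydration, in which a cobalt hydride transfers a hydrogen atom to C17 to give the tertiary C8 radical that is expected to take up O2 from the α face anti to the axial C10 methyl group, the hydroperoxide 6 being reduced by the silane, so that C8 is set as 8α-OH with the new methyl group C17 axial on the β face.

Step 5
Reactants: 7 6α-acetoxy-13,13-ethylenedioxy-14,15-dinorlabdan-8α-ol
Product: 8 6α-acetoxy-13,13-ethylenedioxy-8α-triethylsilyloxy-14,15-dinorlabdane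
Conditions: Et3SiOTf, 2,6-lutidine, CH2Cl2, −40 to 0 °C
Reagents that add atoms: triethylsilyl trifluoromethanesulfonate, CC[Si](CC)(CC)OS(=O)(=O)C(F)(F)F
Why: Silyl triflate silylation is needed for the tertiary 8α-OH and is safe here because the 6-OH is still acetylated and the ketal of a ketone tolerates the lutidine-buffered reagent at low temperature.

Step 6
Reactants: 8 6α-acetoxy-13,13-ethylenedioxy-8α-triethylsilyloxy-14,15-dinorlabdane
Product: 9 13,13-ethylenedioxy-8α-triethylsilyloxy-14,15-dinorlabdan-6α-ol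
Conditions: LiAlH4, THF, 0 °C
Reagents that add atoms: none
Why: Hydride cleavage of the hindered acetate (ester reduction) frees the 6α-OH without touching the tertiary silyl ether or the dioxolane, so the only free hydroxyl of 9 is the one that has to carry the radical.

Step 7
Reactants: 9 13,13-ethylenedioxy-8α-triethylsilyloxy-14,15-dinorlabdan-6α-ol
Product: 12 6α,18-epoxy-13,13-ethylenedioxy-8α-triethylsilyloxy-14,15-dinorlabdane, via hypoiodite 10 (not isolated), via C18 iodide 11 (not isolated)
Conditions: PhI(OAc)2, I2, cyclohexane, hν (visible, tungsten lamp), 40 °C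
Reagents that add atoms: none
Why: Acetyl hypoiodite formed from PhI(OAc)2 and I2 converts the equatorial 6α-OH into hypoiodite 10, whose O–I bond is cleaved by visible light to the O6 radical; this radical takes a hydrogen from the equatorial 4α-methyl C18 through a six-membered chair-like transition state (O6, C6, C5, C4, C18, H) that the syn-pentane (peri) relation of the two equatorial substituents on the trans-decalin makes possible, and the C18 radical is trapped by iodine to give iodide 11. The closest known reaction type is the hypoiodite reaction with trivalent iodine and I2, an alkoxyl-radical 1,5-hydrogen transfer from an unactivated methyl group followed by tetrahydrofuran closure, as used for the angular methyl groups of steroids. The tetrahydrofuran ring (O6–C6–C5–C4–C18) closes by 5-exo-tet displacement of iodide at C18 by O6 and is trans-fused to both ring A and ring B. C4 becomes a stereocentre because only one of its two methyl groups is oxidised, and its configuration (C18 α, C19 β) is fixed by the geometry of C5, C6 and C10 inherited from larixol, no bond at C4 being broken. The step needs C18 to be chosen over the axial 4β-methyl C19 and over C20, and hydrogen transfer to win over β-scission and over oxidation to the 6-ketone: C19 and C20 lie on the β face out of reach of the in-plane O6 radical, the 8-O-triethylsilyl group shuts off the tertiary C8 alkoxyl radical that would fragment the C8–C9 bond, and the dioxolane hydrogens are remote.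

Step 8
Reactants: 12 6α,18-epoxy-13,13-ethylenedioxy-8α-triethylsilyloxy-14,15-dinorlabdane
Product: 13 6α,18-epoxy-8α-triethylsilyloxy-14,15-dinorlabdan-13-one
Conditions: pyridinium p-toluenesulfonate (cat.), acetone/H2O, 50 °C
Reagents that add atoms: water, O
Why: Mild acid-catalysed ketal hydrolysis releases the C13 ketone before the oxidation so that no dioxolane C–H bonds compete for RuO4, and the tertiary silyl ether and the cyclic ether should be stable to the buffered acid.

Step 9
Reactants: 13 6α,18-epoxy-8α-triethylsilyloxy-14,15-dinorlabdan-13-one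
Product: 14 13-oxo-8α-triethylsilyloxy-14,15-dinorlabdan-18,6α-olide
Conditions: RuCl3·xH2O (cat.), NaIO4, CCl4/MeCN/H2O, rt
Reagents that add atoms: sodium periodate (oxygen delivered through RuO4), [Na+].[O-]I(=O)(=O)=O
Why: RuO4 oxidation of an ether to a lactone should attack the exposed C18 methylene and not the C6 methine, whose β hydrogen is screened by the axial methyl groups C17, C19 and C20, while ketone and silyl ether are inert.

Step 10
Reactants: 14 13-oxo-8α-triethylsilyloxy-14,15-dinorlabdan-18,6α-olide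
Product: 15 methyl 6α-hydroxy-13-oxo-8α-triethylsilyloxy-14,15-dinorlabdan-18-oate
Conditions: NaOMe (cat.), MeOH, 0 °C to rt; pH 7 buffer quench
Reagents that add atoms: methanol, CO
Why: Base-catalysed transesterification (lactone methanolysis) should be driven by the strain of a γ-lactone that is trans-fused to both carbocycles, and C4 cannot epimerise because it is quaternary.

Step 11
Reactants: 15 methyl 6α-hydroxy-13-oxo-8α-triethylsilyloxy-14,15-dinorlabdan-18-oate
Product: 16 methyl 13-oxo-6α,8α-bis(triethylsilyloxy)-14,15-dinorlabdan-18-oate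
Conditions: Et3SiOTf, 2,6-lutidine, CH2Cl2, −78 °C
Reagents that add atoms: triethylsilyl trifluoromethanesulfonate, CC[Si](CC)(CC)OS(=O)(=O)C(F)(F)F
Why: Silylation of the 6α-OH with the silyl triflate at −78 °C is much faster than enol silane formation at the methyl ketone under lutidine buffering, and it keeps the 6-alkoxide from re-closing the lactone in the next step.

Step 12
Reactants: 16 methyl 13-oxo-6α,8α-bis(triethylsilyloxy)-14,15-dinorlabdan-18-oate
Product: 18 methyl 6α,8α-bis(triethylsilyloxy)-13-(trifluoromethanesulfonyloxy)-14,15-dinorlabd-13(16)-en-18-oate, via lithium enolate 17 (not isolated)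
Conditions: LiN(i-Pr)2, THF, −78 °C; then PhNTf2, −78 to 0 °C
Reagents that add atoms: N-phenylbis(trifluoromethanesulfonimide), O=S(=O)(N(c1ccccc1)S(=O)(=O)C(F)(F)F)C(F)(F)F
Why: Kinetic deprotonation with the hindered amide base at −78 °C takes a methyl (C16) proton rather than a C12 methylene proton and O-triflation of enolate 17 (enol triflate synthesis) gives the 1-alken-2-yl triflate, the C18 ester having no α hydrogen.

Step 13
Reactants: 19 (S)-3-hydroxydihydrofuran-2(3H)-one
Product: 20 (S)-2,4-dihydroxy-N-methoxy-N-methylbutanamide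
Conditions: MeNH(OMe)·HCl, i-PrMgCl, THF, −20 to 0 °C
Reagents that add atoms: N,O-dimethylhydroxylamine hydrochloride, CNOC.Cl
Why: Aminolysis of the lactone by the magnesium amide of N,O-dimethylhydroxylamine (Weinreb amide formation) opens the ring at the acyl carbon, so no bond to the stereocentre is touched and its (S) configuration is carried over.

Step 14
Reactants: 20 (S)-2,4-dihydroxy-N-methoxy-N-methylbutanamide
Product: 21 (S)-4-(tert-butyldimethylsilyloxy)-2-hydroxy-N-methoxy-N-methylbutanamide
Conditions: t-BuMe2SiCl, imidazole, CH2Cl2, 0 °C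
Reagents that add atoms: tert-butyldimethylsilyl chloride, CC(C)(C)[Si](C)(C)Cl
Why: Silyl chloride with imidazole should silylate the unhindered primary hydroxyl in preference to the secondary hydroxyl next to the amide.

Step 15
Reactants: 21 (S)-4-(tert-butyldimethylsilyloxy)-2-hydroxy-N-methoxy-N-methylbutanamide
Product: 22 (S)-5-(tert-butyldimethylsilyloxy)-3-hydroxypentan-2-one
Conditions: MeMgBr (3 equiv), THF, −20 to 0 °C
Reagents that add atoms: methylmagnesium bromide, C[Mg]Br
Why: Weinreb ketone synthesis, in which the chelated tetrahedral intermediate stops at the ketone stage and the magnesium alkoxide formed from the free hydroxyl by the first equivalent protects the adjacent stereocentre from enolisation.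

Step 16
Reactants: 22 (S)-5-(tert-butyldimethylsilyloxy)-3-hydroxypentan-2-one
Product: 24 (S)-5-[2-(tert-butyldimethylsilyloxy)ethyl]-4-methylfuran-2(5H)-one, via ylide ester 23 (not isolated)
Conditions: Ph3P=C=C=O, toluene, 90 °C
Reagents that add atoms: (triphenylphosphoranylidene)ketene, O=C=C=P(c1ccccc1)(c1ccccc1)c1ccccc1
Why: Bestmann ylide annulation, in which the hydroxyl adds to the ketene to give the ester-stabilised ylide 23 that closes onto the neighbouring ketone by intramolecular Wittig reaction to form the butenolide ring under neutral conditions that leave the carbinol centre as (S).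

Step 17
Reactants: 24 (S)-5-[2-(tert-butyldimethylsilyloxy)ethyl]-4-methylfuran-2(5H)-one
Product: 25 (S)-5-(2-hydroxyethyl)-4-methylfuran-2(5H)-one
Conditions: HF (48% aq.), MeCN, 0 °C
Reagents that add atoms: none
Why: Acidic fluoride desilylation removes the primary silyl ether without base, which would risk epimerising the γ-carbon of the butenolide.

Step 18
Reactants: 25 (S)-5-(2-hydroxyethyl)-4-methylfuran-2(5H)-one
Product: 26 (S)-2-(3-methyl-5-oxo-2,5-dihydrofuran-2-yl)acetaldehyde
Conditions: Dess–Martin periodinane, NaHCO3, CH2Cl2, 0 °C; used at once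
Reagents that add atoms: none
Why: Dess–Martin oxidation under bicarbonate buffering gives the aldehyde without strong base, which matters because this β-acyloxy aldehyde can eliminate the lactone carboxylate.

Step 19
Reactants: 18 methyl 6α,8α-bis(triethylsilyloxy)-13-(trifluoromethanesulfonyloxy)-14,15-dinorlabd-13(16)-en-18-oate; 26 (S)-2-(3-methyl-5-oxo-2,5-dihydrofuran-2-yl)acetaldehyde
Product: 28 coupled C14 allylic alcohols (both C14 epimers), via alkenylchromium species 27 (not isolated)
Conditions: CrCl2 (excess), NiCl2 (cat.), DMF, rt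
Reagents that add atoms: none
Why: Nozaki–Hiyama–Kishi coupling, in which zerovalent nickel inserts into the C–OTf bond, the alkenyl group passes to trivalent chromium (27) and adds only to the aldehyde, leaving ester, lactone and silyl ethers, the new C14 carbinol being expected without useful control and being corrected in steps 20 and 21.

Step 20
Reactants: 28 coupled C14 allylic alcohols
Product: 29 C14 enone (13(16)-en-14-one)
Conditions: Dess–Martin periodinane, NaHCO3, CH2Cl2, 0 °C
Reagents that add atoms: none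
Why: Dess–Martin oxidation of the allylic alcohol mixture converges both C14 epimers on one enone under non-basic conditions that avoid β-elimination of the lactone oxygen.

Step 21
Reactants: 29 C14 enone
Product: 30 (14R)-allylic alcohol
Conditions: (S)-1-methyl-3,3-diphenyltetrahydro-1H,3H-pyrrolo[1,2-c][1,3,2]oxazaborole ((S)-Me-CBS, cat.), catecholborane, toluene, −78 °C
Reagents that add atoms: none
Why: Corey–Bakshi–Shibata reduction, in which the (S)-oxazaborolidine treats the α-branched alkenyl group as the large and the C15 methylene as the small substituent and delivers hydride to give the 14R alcohol by reagent control, catecholborane at −78 °C sparing the butenolide and the ester.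

Step 22
Reactants: 30 (14R)-allylic alcohol
Product: 32 (14S)-hydroperoxide 6,8-bis(triethylsilyl) ether, via mesylate 31 (not isolated)
Conditions: MsCl, Et3N, CH2Cl2, −40 °C; then anhydrous H2O2 in Et2O (large excess), −40 to 0 °C
Reagents that add atoms: hydrogen peroxide, OO
Why: Sulfonate displacement by hydrogen peroxide (an α-effect nucleophile) at the secondary allylic carbon by the SN2 path should invert C14 from R to S, a large excess of H2O2 suppressing dialkyl peroxide formation and the absence of hydroxide protecting the butenolide.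

Step 23
Reactants: 32 (14S)-hydroperoxide 6,8-bis(triethylsilyl) ether
Product: 33 CNP0324515.1 (target)
Conditions: HF·pyridine, pyridine, THF, 0 °C to rt
Reagents that add atoms: none
Why: Buffered HF·pyridine cleaves both triethylsilyl ethers (fluoride desilylation) under conditions that an allylic hydroperoxide, a methyl ester and a butenolide should tolerate.

**Compound list**

1 | larixol, (13S)-labda-8(17),14-diene-6α,13-diol | C=C[C@@](C)(O)CC[C@@H]1[C@@]2(C)CCCC(C)(C)[C@@H]2[C@@H](O)CC1=C | starting material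
2 | larixyl acetate | C=C[C@@](C)(O)CC[C@@H]1[C@@]2(C)CCCC(C)(C)[C@@H]2[C@@H](OC(C)=O)CC1=C | intermediate
3 | 6α-acetoxy-14,15-dinorlabd-8(17)-en-13-one | CC(=O)CC[C@@H]1[C@@]2(C)CCCC(C)(C)[C@@H]2[C@@H](OC(C)=O)CC1=C | intermediate
4 | ethylene glycol | OCCO | starting material
5 | 6α-acetoxy-13,13-ethylenedioxy-14,15-dinorlabd-8(17)-ene | CC1(OCCO1)CC[C@@H]2[C@@]3(C)CCCC(C)(C)[C@@H]3[C@@H](OC(C)=O)CC2=C | intermediate
6 | 6α-acetoxy-13,13-ethylenedioxy-14,15-dinorlabdan-8α-yl hydroperoxide | CC1(OCCO1)CC[C@@H]2[C@@]3(C)CCCC(C)(C)[C@@H]3[C@@H](OC(C)=O)C[C@@]2(C)OO | intermediate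
7 | 6α-acetoxy-13,13-ethylenedioxy-14,15-dinorlabdan-8α-ol | CC1(OCCO1)CC[C@@H]2[C@@]3(C)CCCC(C)(C)[C@@H]3[C@@H](OC(C)=O)C[C@@]2(C)O | intermediate
8 | 6α-acetoxy-13,13-ethylenedioxy-8α-triethylsilyloxy-14,15-dinorlabdane | CC1(OCCO1)CC[C@@H]2[C@@]3(C)CCCC(C)(C)[C@@H]3[C@@H](OC(C)=O)C[C@@]2(C)O[Si](CC)(CC)CC | intermediate
9 | 13,13-ethylenedioxy-8α-triethylsilyloxy-14,15-dinorlabdan-6α-ol (key-step precursor) | CC1(OCCO1)CC[C@@H]2[C@@]3(C)CCCC(C)(C)[C@@H]3[C@@H](O)C[C@@]2(C)O[Si](CC)(CC)CC | intermediate
10 | 6α-hypoiodite of 9 | CC1(OCCO1)CC[C@@H]2[C@@]3(C)CCCC(C)(C)[C@@H]3[C@@H](OI)C[C@@]2(C)O[Si](CC)(CC)CC | intermediate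
11 | 13,13-ethylenedioxy-18-iodo-8α-triethylsilyloxy-14,15-dinorlabdan-6α-ol | CC1(OCCO1)CC[C@@H]2[C@@]3(C)CCC[C@@](C)(CI)[C@@H]3[C@@H](O)C[C@@]2(C)O[Si](CC)(CC)CC | intermediate
12 | 6α,18-epoxy-13,13-ethylenedioxy-8α-triethylsilyloxy-14,15-dinorlabdane (key-step product) | CC1(OCCO1)CC[C@@H]2[C@@]3(C)CCC[C@@](C)(CO4)[C@@H]3[C@@H]4C[C@@]2(C)O[Si](CC)(CC)CC | intermediate
13 | 6α,18-epoxy-8α-triethylsilyloxy-14,15-dinorlabdan-13-one | CC(=O)CC[C@@H]1[C@@]2(C)CCC[C@@](C)(CO3)[C@@H]2[C@@H]3C[C@@]1(C)O[Si](CC)(CC)CC | intermediate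
14 | 13-oxo-8α-triethylsilyloxy-14,15-dinorlabdan-18,6α-olide | CC(=O)CC[C@@H]1[C@@]2(C)CCC[C@@](C)(C(=O)O3)[C@@H]2[C@@H]3C[C@@]1(C)O[Si](CC)(CC)CC | intermediate
15 | methyl 6α-hydroxy-13-oxo-8α-triethylsilyloxy-14,15-dinorlabdan-18-oate | CC(=O)CC[C@@H]1[C@@]2(C)CCC[C@@](C)(C(=O)OC)[C@@H]2[C@@H](O)C[C@@]1(C)O[Si](CC)(CC)CC | intermediate
16 | methyl 13-oxo-6α,8α-bis(triethylsilyloxy)-14,15-dinorlabdan-18-oate | CC(=O)CC[C@@H]1[C@@]2(C)CCC[C@@](C)(C(=O)OC)[C@@H]2[C@@H](O[Si](CC)(CC)CC)C[C@@]1(C)O[Si](CC)(CC)CC | intermediate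
17 | lithium 13(16)-en-13-olate of 16 | [Li+].[O-]C(=C)CC[C@@H]1[C@@]2(C)CCC[C@@](C)(C(=O)OC)[C@@H]2[C@@H](O[Si](CC)(CC)CC)C[C@@]1(C)O[Si](CC)(CC)CC | intermediate
18 | methyl 6α,8α-bis(triethylsilyloxy)-13-(trifluoromethanesulfonyloxy)-14,15-dinorlabd-13(16)-en-18-oate | C=C(OS(=O)(=O)C(F)(F)F)CC[C@@H]1[C@@]2(C)CCC[C@@](C)(C(=O)OC)[C@@H]2[C@@H](O[Si](CC)(CC)CC)C[C@@]1(C)O[Si](CC)(CC)CC | intermediate
19 | (S)-3-hydroxydihydrofuran-2(3H)-one | O[C@H]1CCOC1=O | starting material
20 | (S)-2,4-dihydroxy-N-methoxy-N-methylbutanamide | O[C@@H](CCO)C(=O)N(C)OC | intermediate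
21 | (S)-4-(tert-butyldimethylsilyloxy)-2-hydroxy-N-methoxy-N-methylbutanamide | O[C@@H](CCO[Si](C)(C)C(C)(C)C)C(=O)N(C)OC | intermediate
22 | (S)-5-(tert-butyldimethylsilyloxy)-3-hydroxypentan-2-one | CC(=O)[C@@H](O)CCO[Si](C)(C)C(C)(C)C | intermediate
23 | (triphenylphosphoranylidene)acetate ester of 22 | CC(=O)[C@@H](OC(=O)C=P(c1ccccc1)(c1ccccc1)c1ccccc1)CCO[Si](C)(C)C(C)(C)C | intermediate
24 | (S)-5-[2-(tert-butyldimethylsilyloxy)ethyl]-4-methylfuran-2(5H)-one | CC(C)(C)[Si](C)(C)OCC[C@@H]1OC(=O)C=C1C | intermediate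
25 | (S)-5-(2-hydroxyethyl)-4-methylfuran-2(5H)-one | OCC[C@@H]1OC(=O)C=C1C | intermediate
26 | (S)-2-(3-methyl-5-oxo-2,5-dihydrofuran-2-yl)acetaldehyde | O=CC[C@@H]1OC(=O)C=C1C | intermediate
27 | C13 alkenylchromium dichloride from 18 | C=C([Cr](Cl)Cl)CC[C@@H]1[C@@]2(C)CCC[C@@](C)(C(=O)OC)[C@@H]2[C@@H](O[Si](CC)(CC)CC)C[C@@]1(C)O[Si](CC)(CC)CC | intermediate
28 | coupled allylic alcohols, C14 epimer mixture, 6,8-bis(triethylsilyl) ether | C=C(CC[C@@H]1[C@@]2(C)CCC[C@@](C)(C(=O)OC)[C@@H]2[C@@H](O[Si](CC)(CC)CC)C[C@@]1(C)O[Si](CC)(CC)CC)C(O)C[C@@H]1OC(=O)C=C1C | intermediate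
29 | C14 enone, 6,8-bis(triethylsilyl) ether | C=C(CC[C@@H]1[C@@]2(C)CCC[C@@](C)(C(=O)OC)[C@@H]2[C@@H](O[Si](CC)(CC)CC)C[C@@]1(C)O[Si](CC)(CC)CC)C(=O)C[C@@H]1OC(=O)C=C1C | intermediate
30 | (14R)-allylic alcohol, 6,8-bis(triethylsilyl) ether | C=C(CC[C@@H]1[C@@]2(C)CCC[C@@](C)(C(=O)OC)[C@@H]2[C@@H](O[Si](CC)(CC)CC)C[C@@]1(C)O[Si](CC)(CC)CC)[C@@H](C[C@@H]1OC(=O)C=C1C)O | intermediate
31 | (14R)-methanesulfonate of 30 | C=C(CC[C@@H]1[C@@]2(C)CCC[C@@](C)(C(=O)OC)[C@@H]2[C@@H](O[Si](CC)(CC)CC)C[C@@]1(C)O[Si](CC)(CC)CC)[C@@H](C[C@@H]1OC(=O)C=C1C)OS(C)(=O)=O | intermediate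
32 | (14S)-hydroperoxide, 6,8-bis(triethylsilyl) ether | C=C(CC[C@@H]1[C@@]2(C)CCC[C@@](C)(C(=O)OC)[C@@H]2[C@@H](O[Si](CC)(CC)CC)C[C@@]1(C)O[Si](CC)(CC)CC)[C@H](C[C@@H]1OC(=O)C=C1C)OO | intermediate
33 | CNP0324515.1 | C=C(CC[C@@H]1[C@@]2(C)CCC[C@@](C)(C(=O)OC)[C@@H]2[C@@H](O)C[C@@]1(C)O)[C@H](C[C@@H]1OC(=O)C=C1C)OO | target

**Summary**

Total step count: 23. Longest linear sequence: 17 steps (steps 1–12 and 19–23, from larixol); the butenolide aldehyde takes 6 steps (steps 13–18).

Steps most likely to fail:

Step 7. The O6 radical may be diverted before it transfers hydrogen (oxidation to the 6-ketone, β-scission of C5–C6, over-iodination at C18), or iodide 11 may close slowly because the new ring is trans-fused to both carbocycles. The fallback sets out from 9 and comes back at 14; it keeps the same C–H bond as the target but needs neither iodine nor an SN2 ring closure. NOCl in pyridine at −20 °C gives the 6α-nitrite F1. Barton nitrite photolysis (Hg lamp, Pyrex, benzene) should move NO to C18 to give the C18 nitroso compound F2, which tautomerises on warming in i-PrOH to the 18-oxime F3. TiCl3 with NH4OAc in aqueous THF cleaves the oxime, and the 18-aldehyde closes with the 6α-OH to the lactol F4. Oxidation with (n-Pr4N)RuO4 and N-methylmorpholine N-oxide gives the lactone ketal F5, and pyridinium p-toluenesulfonate in wet acetone gives 14, so that step 9 is no longer needed.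

Step 22. Substitution at the allylic C14 may leak into the SN2' path or into ionisation with loss of configuration, the mesylate may eliminate towards C15, or peroxide may attack the butenolide. The fallback sets out from 28 (both C14 epimers serve, so steps 20 and 21 fall away) and comes back at 32. Myers reductive transposition with 2-nitrobenzenesulfonylhydrazide, PPh3 and diethyl azodicarboxylate in THF at −30 °C gives the N-allyl sulfonylhydrazine F6. On warming this loses sulfinic acid to the allylic diazene F7, which loses N2 by retro-ene shift to the (E)-13(14)-alkene F8. A Schenck ene reaction with singlet oxygen (O2, tetraphenylporphyrin, hν, CH2Cl2, 0 °C) then places OOH on C14 with shift of the double bond to C13=C16. This fallback gives up stereocontrol at C14: 32 would have to be separated from its C14 epimer and from the C13 hydroperoxide regioisomer.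

Step 4. Facial selectivity in the capture of O2 by the planar C8 radical may be poor and give the 8β-alcohol. The fallback sets out from 5 and comes back at 7. mCPBA with NaHCO3 in CH2Cl2 should attack the exocyclic alkene from the α face, anti to the C10 methyl, to give the 8α,17-epoxide F9. LiAlH4 in THF opens it at C17 and also removes the acetate to give the 6α,8α-diol F10. Ac2O in pyridine re-acetylates only the secondary 6-OH and gives 7.

**Further compounds**

F1 | step 7 | 6α-nitrite of 9 | CC1(OCCO1)CC[C@@H]2[C@@]3(C)CCCC(C)(C)[C@@H]3[C@@H](ON=O)C[C@@]2(C)O[Si](CC)(CC)CC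
F2 | step 7 | 13,13-ethylenedioxy-18-nitroso-8α-triethylsilyloxy-14,15-dinorlabdan-6α-ol | CC1(OCCO1)CC[C@@H]2[C@@]3(C)CCC[C@@](C)(CN=O)[C@@H]3[C@@H](O)C[C@@]2(C)O[Si](CC)(CC)CC
F3 | step 7 | 13,13-ethylenedioxy-6α-hydroxy-8α-triethylsilyloxy-14,15-dinorlabdan-18-al oxime | CC1(OCCO1)CC[C@@H]2[C@@]3(C)CCC[C@@](C)(C=NO)[C@@H]3[C@@H](O)C[C@@]2(C)O[Si](CC)(CC)CC
F4 | step 7 | 6α,18-epoxy-13,13-ethylenedioxy-8α-triethylsilyloxy-14,15-dinorlabdan-18-ol (lactol) | CC1(OCCO1)CC[C@@H]2[C@@]3(C)CCC[C@@](C)(C(O)O4)[C@@H]3[C@@H]4C[C@@]2(C)O[Si](CC)(CC)CC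
F5 | step 7 | 13,13-ethylenedioxy-8α-triethylsilyloxy-14,15-dinorlabdan-18,6α-olide | CC1(OCCO1)CC[C@@H]2[C@@]3(C)CCC[C@@](C)(C(=O)O4)[C@@H]3[C@@H]4C[C@@]2(C)O[Si](CC)(CC)CC
F6 | step 22 | C14 N-(2-nitrobenzenesulfonyl)hydrazine from 28 | C=C(CC[C@@H]1[C@@]2(C)CCC[C@@](C)(C(=O)OC)[C@@H]2[C@@H](O[Si](CC)(CC)CC)C[C@@]1(C)O[Si](CC)(CC)CC)C(C[C@@H]1OC(=O)C=C1C)N(N)S(=O)(=O)c1ccccc1[N+](=O)[O-]
F7 | step 22 | C14 allylic diazene | C=C(CC[C@@H]1[C@@]2(C)CCC[C@@](C)(C(=O)OC)[C@@H]2[C@@H](O[Si](CC)(CC)CC)C[C@@]1(C)O[Si](CC)(CC)CC)C(C[C@@H]1OC(=O)C=C1C)N=N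
F8 | step 22 | (E)-13(14)-alkene, 6,8-bis(triethylsilyl) ether | C/C(CC[C@@H]1[C@@]2(C)CCC[C@@](C)(C(=O)OC)[C@@H]2[C@@H](O[Si](CC)(CC)CC)C[C@@]1(C)O[Si](CC)(CC)CC)=C\C[C@@H]1OC(=O)C=C1C
F9 | step 4 | 6α-acetoxy-8α,17-epoxy-13,13-ethylenedioxy-14,15-dinorlabdane | CC1(OCCO1)CC[C@@H]2[C@@]3(C)CCCC(C)(C)[C@@H]3[C@@H](OC(C)=O)C[C@]24CO4
F10 | step 4 | 13,13-ethylenedioxy-14,15-dinorlabdane-6α,8α-diol | CC1(OCCO1)CC[C@@H]2[C@@]3(C)CCCC(C)(C)[C@@H]3[C@@H](O)C[C@@]2(C)O
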